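The carbocycle (C1 conjugated ketone, C2, C3 the oxygen-bearing alkene carbon, C4 with methyl and prenyl, C5 ketone, C6 with prenyl and isobutyryl) is cut at C2–C3 and C5–C6, giving a 1,3-diketone that carries the protected side chain (C6–C1–C2) and a methyl(prenyl)malonyl unit (C3–C4–C5). In the key step the diketone dianion is acylated at its terminal carbon by an acid chloride and its central carbon then closes onto the neighbouring methyl ester: two C–C bonds and the six-membered ring in one operation. The step exploits C4, a quaternary carbon flanked by the C3 and C5 carbonyls, whose handedness is installed beforehand by making the two malonate carboxyls chemically different. Precursors: acetonide diketone 18 and half-ester chloride 11.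

Key step: step 11

Locants: carbocycle as above; the furan OCH carbon is C2' and the furan CH2 carbon is C3'; precursor atoms carry the locants of the atoms they become. Prenyl = 3-methylbut-2-en-1-yl.

Assumption: the (R,R)-antipode of the phase-transfer catalyst is taken to give (2R)-6, by analogy with its reported sense for other allylic bromides on this malonate; should correlation of 10 show the opposite sense, the (S,S)-antipode is used with nothing else changed.

Step 1
Reactants: 1 2,2,5-trimethyl-1,3-dioxane-4,6-dione (methyl Meldrum's acid)
Product: 2 racemic 3-(tert-butoxy)-2-methyl-3-oxopropanoic acid (mono-tert-butyl methylmalonate)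
Conditions: t-BuOH, reflux
Reagents that add atoms: tert-butanol, CC(C)(C)O
Why: Alcoholysis of the cyclic acylal by tert-butanol opens the ring and expels acetone to give the malonic half ester directly, a standard Meldrum's acid ring opening in which the labile C–H stereocenter is of no consequence.

Step 2
Reactants: 2 mono-tert-butyl methylmalonate; 3 2,2-diphenylethanol
Product: 4 racemic tert-butyl 2,2-diphenylethyl 2-methylpropanedioate
Conditions: EDC·HCl, DMAP (cat.), CH2Cl2, 0 → 23 °C
Reagents that add atoms: none
Why: Carbodiimide-mediated (Steglich-type) esterification of an unhindered acid with a primary alcohol should give the mixed malonate whose two bulky, differently shaped ester groups are what the chiral catalyst of the next step distinguishes.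

Step 3
Reactants: 4 mixed methylmalonate; 5 prenyl bromide
Product: 6 (2R)-1-tert-butyl 3-(2,2-diphenylethyl) 2-methyl-2-prenylpropanedioate
Conditions: (R,R)-3,4,5-trifluorophenyl-NAS bromide (C2-symmetric N-spiro bis(binaphthyl)ammonium bromide, 5 mol %), 50% aq. KOH, toluene, −40 °C
Reagents that add atoms: none
Why: Enantioselective phase-transfer alkylation, in which the tight ion pair between the malonate enolate and the chiral ammonium cation exposes one enantiotopic face to SN2 attack on prenyl bromide, should set the quaternary carbon (the later C4) under catalyst control, a reaction type established for this malonate with allylic and benzylic bromides.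

Step 4
Reactants: 6 mixed prenylated malonate
Product: 8 1-tert-butyl 3-methyl (2R)-2-methyl-2-prenylpropanedioate, via potassium carboxylate 7 (not isolated)
Conditions: KOH (1 M in MeOH), 23 → 40 °C; evaporate; MeI, DMF, 23 °C
Reagents that add atoms: potassium hydroxide, [K+].[OH-]; iodomethane, CI
Why: Saponification should attack only the primary diphenylethyl ester because the tert-butyl ester resists hydroxide, and SN2 methylation of the resulting carboxylate exchanges the large ester for the small methyl ester needed as the Dieckmann acceptor without touching the quaternary center.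

Step 5
Reactants: 8 tert-butyl methyl diester
Product: 10 (2S)-3-methoxy-2-methyl-2-prenyl-3-oxopropanoic acid, via trimethylsilyl ester 9 (not isolated)
Conditions: Me3SiOTf, 2,6-lutidine, CH2Cl2, 0 °C; aq. citric acid work-up
Reagents that add atoms: none
Why: Silyl triflate-promoted cleavage of the tert-butyl ester (loss of isobutene) under lutidine buffering should leave the methyl ester and the acid-sensitive prenyl alkene alone, and the silyl ester is hydrolysed on work-up, so the carboxyl that carried tert-butyl is the one set free.

Step 6
Reactants: 10 half acid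
Product: 11 methyl (2R)-2-(chlorocarbonyl)-2,5-dimethylhex-4-enoate
Conditions: (COCl)2, DMF (cat.), CH2Cl2, 0 → 23 °C; volatiles removed
Reagents that add atoms: oxalyl chloride, O=C(Cl)C(Cl)=O
Why: Vilsmeier-type acid chloride formation gives only gaseous by-products, and since the carbon next to the carbonyl has no hydrogen the chloride cannot form a ketene and keeps its configuration (the descriptor changes from S to R only through the priority rules).

Step 7
Reactants: 12 nerol
Product: 13 [(2R,3S)-3-methyl-3-(4-methylpent-3-en-1-yl)oxiran-2-yl]methanol
Conditions: Ti(OiPr)4 (cat.), D-(−)-diisopropyl tartrate, t-BuOOH, 4 Å MS, CH2Cl2, −20 °C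
Reagents that add atoms: tert-butyl hydroperoxide, CC(C)(C)OO
Why: Sharpless asymmetric epoxidation delivers oxygen through the titanium tartrate alkoxide complex to one face of the allylic alkene only, which should set C2 (R) and C3 (S) together under reagent control and leave the remote trisubstituted alkene untouched.

Step 8
Reactants: 13 epoxy alcohol
Product: 14 (2S)-6-methyl-2-[(2S)-oxiran-2-yl]hept-5-en-2-ol
Conditions: NaOH (0.5 M aq.), t-BuOH, 23 °C; chromatographic separation, recovered 13 resubmitted
Reagents that add atoms: none
Why: Payne rearrangement, in which the primary alkoxide opens the oxirane at the secondary carbon with inversion (setting the later C2' as S) while the tertiary carbinol keeps its C–O bond, should give the terminal epoxide as one partner of an equilibrium from which it is separated.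

Step 9
Reactants: 15 5-methylhexane-2,4-dione; 14 hydroxy epoxide
Product: 17 (8S,9S)-8,9-dihydroxy-2,9,13-trimethyltetradec-12-ene-3,5-dione, via dilithio diketone dianion 16 (not isolated)
Conditions: 15, LiN(iPr)2 (2.1 equiv), THF, −78 → 0 °C; lithium alkoxide of 14 (n-BuLi, THF, −78 °C); 0 → 23 °C; aq. NH4Cl
Reagents that add atoms: none
Why: γ-Alkylation of a 1,3-diketone dianion, whose kinetically formed terminal carbanion (methyl deprotonated in preference to the isobutyryl methine) opens the terminal epoxide at its CH2 group by SN2, should join the fragments without touching either stereocenter.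

Step 10
Reactants: 17 dihydroxy diketone
Product: 18 6-methyl-1-[(4S,5S)-2,2,5-trimethyl-5-(4-methylpent-3-en-1-yl)-1,3-dioxolan-4-yl]heptane-3,5-dione
Conditions: Me2C(OMe)2, PPTS (cat.), CH2Cl2, 23 °C
Reagents that add atoms: 2,2-dimethoxypropane, COC(C)(C)OC
Why: Acid-catalysed transketalisation should close the five-membered dioxolane of the vicinal diol quickly under mild acid, masking both hydroxyls for the strongly basic key step and keeping the secondary hydroxyl from forming a cyclic hemiketal with the diketone.

Step 11
Reactants: 18 acetonide diketone; 11 half-ester chloride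
Product: 21 enolised acyl trione acetonide (C4 S), via dilithio dianion 19 (not isolated), via open-chain triketo ester 20 (not isolated)
Conditions: 18, LiN(iPr)2 (2.1 equiv), THF, −78 → 0 °C; LiN(SiMe3)2 (2.2 equiv); 11, −78 °C → 23 °C; aq. citric acid
Reagents that add atoms: none
Why: Two equivalents of LiN(iPr)2 convert 18 into dianion 19 (central carbon C6 and the methylene C2, not the hindered isobutyryl methine), and its more basic terminal carbon C2 adds to the acid chloride of 11 to make the C2–C3 bond (20), while LiN(SiMe3)2 takes up the proton of the newly formed acidic site so that unreacted 19 is not quenched. On warming, the central carbon C6 of fully enolised 20 attacks the methyl ester and makes the C5–C6 bond, a Dieckmann-type 6-exo-trig closure (the enolate double bond can lie outside the forming ring, on the isobutyryl side) that forms the six-membered carbocycle. The closest known reaction type is terminal C-acylation of 1,3-dicarbonyl dianions followed by Claisen cyclisation, used to build phloroglucinol-level triones from a three-carbon dinucleophile and a malonyl dielectrophile. No stereocenter is made: C4 is carried in from 11 and becomes (S) in the ring solely because C3 stems from the chloride and C5 from the ester, and C2' and the carbinol carbon are spectators (the acetal oxygen is γ to the carbanion, so β-elimination is not possible). The selectivity needed is the pairing of C2 with the chloride first and C6 with the ester second; it rests on the wide reactivity gaps between acid chloride and neopentyl-type ester and between terminal and central carbanion, and on 11 having no α-hydrogen, so that it cannot racemise via a ketene. Enol lactones from O-attack should be reopened by the lithium methoxide set free, and the doubly deprotonated acyl trione, being the most acidic species present, collects the material.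

Step 12
Reactants: 21 enolised acyl trione acetonide
Product: 23 dihydrofuran-fused enolised triketone (2S,7S; side chain 2S), via diol trione 22 (not isolated)
Conditions: HCl (1 M aq.)–THF (1:3), 23 °C; then toluene, PPTS (cat.), 4 Å MS, 40 °C
Reagents that add atoms: none
Why: Aqueous acid hydrolyses the acetonide, and the freed secondary C2' hydroxyl should then add to C3 of the vinylogous acid and lose water (hemiketalisation–dehydration to a cyclic vinylogous ester, 5-exo) with retention at C2', C3 being preferred because C1 is tied into the hydrogen-bonded isobutyryl chelate that the product keeps, whereas the tertiary hydroxyl is hindered and could only form a six-membered ring.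

Step 13
Reactants: 23 dihydrofuran triketone; 24 prenyl acetate
Product: 25 (2S,5R,7S)-2-[(2S)-2-hydroxy-6-methylhept-5-en-2-yl]-7-methyl-5,7-diprenyl-5-(2-methylpropanoyl)-2,3-dihydro-1-benzofuran-4,6(5H,7H)-dione (target)
Conditions: Pd(PPh3)4 (5 mol %), Et3N, THF, 23 → 40 °C
Reagents that add atoms: none
Why: Tsuji–Trost allylation, in which the soft triethylammonium triketonate attacks the unsubstituted terminus of the 1,1-dimethylallyl palladium cation through carbon C6 (kinetic O-prenyl enol ethers re-ionise, and C2 is no longer nucleophilic), should place the new prenyl group on the ring face opposite the larger C4 substituent, the C4 prenyl, and so set C6 as R by substrate control.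

Compound list
1 | 2,2,5-trimethyl-1,3-dioxane-4,6-dione | CC1C(=O)OC(C)(C)OC1=O | starting material
2 | 3-(tert-butoxy)-2-methyl-3-oxopropanoic acid (racemic) | CC(C(=O)O)C(=O)OC(C)(C)C | intermediate
3 | 2,2-diphenylethanol | OCC(c1ccccc1)c1ccccc1 | starting material
4 | tert-butyl 2,2-diphenylethyl 2-methylpropanedioate (racemic) | CC(C(=O)OC(C)(C)C)C(=O)OCC(c1ccccc1)c1ccccc1 | intermediate
5 | prenyl bromide (1-bromo-3-methylbut-2-ene) | CC(C)=CCBr | starting material
6 | 1-tert-butyl 3-(2,2-diphenylethyl) (2R)-2-methyl-2-(3-methylbut-2-en-1-yl)propanedioate | CC(C)(C)OC(=O)[C@](C)(CC=C(C)C)C(=O)OCC(c1ccccc1)c1ccccc1 | intermediate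
7 | potassium (2R)-3-tert-butoxy-2-methyl-2-(3-methylbut-2-en-1-yl)-3-oxopropanoate | CC(C)(C)OC(=O)[C@](C)(CC=C(C)C)C(=O)[O-].[K+] | intermediate (not isolated)
8 | 1-tert-butyl 3-methyl (2R)-2-methyl-2-(3-methylbut-2-en-1-yl)propanedioate | CC(C)(C)OC(=O)[C@](C)(CC=C(C)C)C(=O)OC | intermediate
9 | methyl trimethylsilyl (2R)-2-methyl-2-(3-methylbut-2-en-1-yl)propanedioate | C[Si](C)(C)OC(=O)[C@](C)(CC=C(C)C)C(=O)OC | intermediate (not isolated)
10 | (2S)-3-methoxy-2-methyl-2-(3-methylbut-2-en-1-yl)-3-oxopropanoic acid | OC(=O)[C@](C)(CC=C(C)C)C(=O)OC | intermediate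
11 | methyl (2R)-2-(chlorocarbonyl)-2,5-dimethylhex-4-enoate | ClC(=O)[C@](C)(CC=C(C)C)C(=O)OC | intermediate
12 | nerol ((2Z)-3,7-dimethylocta-2,6-dien-1-ol) | CC(C)=CCC/C(C)=C\CO | starting material
13 | [(2R,3S)-3-methyl-3-(4-methylpent-3-en-1-yl)oxiran-2-yl]methanol | CC(C)=CCC[C@]1(C)O[C@@H]1CO | intermediate
14 | (2S)-6-methyl-2-[(2S)-oxiran-2-yl]hept-5-en-2-ol | CC(C)=CCC[C@](C)(O)[C@@H]1CO1 | intermediate
15 | 5-methylhexane-2,4-dione (isobutyrylacetone) | CC(C)C(=O)CC(C)=O | starting material
16 | dilithium 5-methylhexa-1,3-diene-2,4-bis(olate) (dianion of 15) | [Li+].[Li+].C=C([O-])C=C([O-])C(C)C | intermediate (not isolated)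
17 | (8S,9S)-8,9-dihydroxy-2,9,13-trimethyltetradec-12-ene-3,5-dione | CC(C)=CCC[C@](C)(O)[C@@H](O)CCC(=O)CC(=O)C(C)C | intermediate
18 | 6-methyl-1-[(4S,5S)-2,2,5-trimethyl-5-(4-methylpent-3-en-1-yl)-1,3-dioxolan-4-yl]heptane-3,5-dione | CC(C)=CCC[C@]1(C)OC(C)(C)O[C@H]1CCC(=O)CC(=O)C(C)C | intermediate
19 | dilithium dianion of 18 (bis-enolate, carbanion at C2) | [Li+].[Li+].CC(C)=CCC[C@]1(C)OC(C)(C)O[C@H]1CC=C([O-])C=C([O-])C(C)C | intermediate (not isolated)
20 | methyl (2S)-2,8-dimethyl-2-(3-methylbut-2-en-1-yl)-3,5,7-trioxo-4-{[(4S,5S)-2,2,5-trimethyl-5-(4-methylpent-3-en-1-yl)-1,3-dioxolan-4-yl]methyl}nonanoate (C4 of the chain unassigned, enolisable) | CC(C)=CCC[C@]1(C)OC(C)(C)O[C@H]1CC(C(=O)CC(=O)C(C)C)C(=O)[C@](C)(CC=C(C)C)C(=O)OC | intermediate (not isolated)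
21 | (6S)-3,5-dihydroxy-6-methyl-6-(3-methylbut-2-en-1-yl)-2-(2-methylpropanoyl)-4-{[(4S,5S)-2,2,5-trimethyl-5-(4-methylpent-3-en-1-yl)-1,3-dioxolan-4-yl]methyl}cyclohexa-2,4-dien-1-one | CC(C)=CCC[C@]1(C)OC(C)(C)O[C@H]1CC2=C(O)[C@](C)(CC=C(C)C)C(=O)C(C(=O)C(C)C)=C2O | intermediate
22 | (6S)-4-[(2S,3S)-2,3-dihydroxy-3,7-dimethyloct-6-en-1-yl]-3,5-dihydroxy-6-methyl-6-(3-methylbut-2-en-1-yl)-2-(2-methylpropanoyl)cyclohexa-2,4-dien-1-one | CC(C)=CCC[C@](C)(O)[C@@H](O)CC1=C(O)[C@](C)(CC=C(C)C)C(=O)C(C(=O)C(C)C)=C1O | intermediate (not isolated)
23 | (2S,7S)-4-hydroxy-2-[(2S)-2-hydroxy-6-methylhept-5-en-2-yl]-7-methyl-7-(3-methylbut-2-en-1-yl)-5-(2-methylpropanoyl)-2,3-dihydro-1-benzofuran-6(7H)-one | CC(C)=CCC[C@](C)(O)[C@@H]1CC2=C(O1)[C@](C)(CC=C(C)C)C(=O)C(C(=O)C(C)C)=C2O | intermediate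
24 | prenyl acetate (3-methylbut-2-en-1-yl acetate) | CC(=O)OCC=C(C)C | starting material
25 | (2S,5R,7S)-2-[(2S)-2-hydroxy-6-methylhept-5-en-2-yl]-7-methyl-5,7-bis(3-methylbut-2-en-1-yl)-5-(2-methylpropanoyl)-2,3-dihydro-1-benzofuran-4,6(5H,7H)-dione | CC(C)=CCC[C@](C)(O)[C@@H]1CC2=C(O1)[C@](C)(CC=C(C)C)C(=O)[C@](CC=C(C)C)(C(=O)C(C)C)C2=O | target

Total step count: 13. Longest linear sequence: 9 steps (steps 1–6, then 11–13); the nerol branch contributes 7 (steps 7–13).

Steps most likely to fail

Step 11. What may go wrong: proton exchange between the acylated intermediate and unreacted dianion, O-acylation or over-acylation by the acid chloride, or a ring closure onto the hindered ester that stalls at the open-chain or enol-lactone stage. Fallback, setting out from 18 and 11 and returning at 21: 18 is converted with Me3SiCl/Et3N and then LiN(iPr)2/Me3SiCl into the 1,3-bis(trimethylsilyloxy)-1,3-diene F1. F1 is acylated at its terminal carbon by 11 without base (CH2Cl2, −78 → 20 °C, Me3SiOTf as catalyst if needed), and aqueous work-up gives triketo ester 20, now isolated. NaOMe in MeOH then closes 20 to 21 in a separate Dieckmann step. The bonds formed and their order are unchanged.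

Step 13. What may go wrong: poor facial selectivity at C6, because methyl and prenyl on C4 differ little close to the ring; also O-allylation that does not revert, or attack at the substituted allyl terminus. Fallback, setting out from 23 and returning at 25: catalyst-controlled asymmetric allylic alkylation of 23 with allyl acetate, Pd2(dba)3·CHCl3 and the antipode of the DACH-phenyl Trost ligand that reinforces the substrate bias (Et3N, CH2Cl2) gives the C6-allyl triketone F2. Cross-metathesis of F2 with 2-methylbut-2-ene (second-generation Grubbs catalyst, CH2Cl2, 40 °C) turns allyl into prenyl and gives 25; the other trisubstituted alkenes only undergo degenerate exchange.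

Step 12. What may go wrong: closure of the C2' hydroxyl onto C1 instead of C3, giving the regioisomeric furan, or acid-induced cyclisation of a prenyl group onto an enol oxygen. Fallback, setting out from 21 and returning at 25: the order of the last two steps is reversed. Tsuji–Trost prenylation of 21 under the conditions of step 13 should occur at C6, the carbon of the most acidic (triketone) unit, and gives the C6-prenylated acetonide trione F3. Acid treatment of F3 as in step 12 then removes the acetonide and closes the furan, now with C1 flanked by the fully substituted C6 and therefore the more hindered carbonyl, to give 25 directly.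

Further compounds
F1 | step 11 | 1,3-bis(trimethylsilyloxy)-1,3-diene of 18 (silyl enol ethers at both former carbonyls, dioxolane 4S,5S) | CC(C)=CCC[C@]1(C)OC(C)(C)O[C@H]1CC=C(O[Si](C)(C)C)C=C(O[Si](C)(C)C)C(C)C
F2 | step 13 | (2S,5R,7S)-5-allyl-2-[(2S)-2-hydroxy-6-methylhept-5-en-2-yl]-7-methyl-7-(3-methylbut-2-en-1-yl)-5-(2-methylpropanoyl)-2,3-dihydro-1-benzofuran-4,6(5H,7H)-dione | CC(C)=CCC[C@](C)(O)[C@@H]1CC2=C(O1)[C@](C)(CC=C(C)C)C(=O)[C@](CC=C)(C(=O)C(C)C)C2=O
F3 | step 12 | C6-prenylated acetonide trione (C4 S, C6 R, dioxolane 4S,5S; enol at C3) | CC(C)=CCC[C@]1(C)OC(C)(C)O[C@H]1CC2=C(O)[C@](C)(CC=C(C)C)C(=O)[C@](CC=C(C)C)(C(=O)C(C)C)C2=O
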